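The numbers in the tables were computed with constants of no real substance; the scatter is artificial.

The target in these runs does not keep. In the teal run its share of target plus other capture product reads 59.0 % at 1.00 h and 10.8 % at 12.0 h, so a share says little without the age of the product at 60 °C.

| setting | red | teal | ochre | violet | winter | summer | noon | midnight |
|---|---|---|---|---|---|---|---|---|
| starting material | 0.044 M | 0.044 M | 0.044 M | 0.044 M | 0.044 M (fed, over 8.0 h) | 0.044 M (fed, over 50 min) | 0.044 M | 0.044 M (fed, over 8.0 h) |
| first nucleophile | 0.70 equiv | 0.70 equiv | 0.70 equiv | 0.70 equiv | 0.700 equiv | 0.700 equiv | 0.700 equiv | 0.700 equiv |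
| second nucleophile | 1.8 equiv | 1.8 equiv | 1.8 equiv | 3.6 equiv | 1.80 equiv | 1.80 equiv | 1.80 equiv | 1.80 equiv |
| protic impurity | 0.044 M | 0.029 M | 0.066 M | 0.044 M | 0.0440 M | 0.0440 M | 0.0440 M | 0.0440 M |
| temperature | 45 °C | 60 °C | 45 °C | 60 °C | 60 °C | 60 °C | 60 °C |  |
| remark | run made earlier | run made earlier | run made earlier | run made earlier | all else is in the flask from the start; the feed brings no volume worth counting | all else is in the flask from the start; the feed brings no volume worth counting | everything together at the start | the addition at 40 °C, then warmed to 60 °C; the feed brings no volume worth counting |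
| time |  |  |  |  | 10 h | 10 h | 10 h | 10 h |

- red (time / h: target / %, other capture product / %): 4.00: 10.6, 5.3; 8.00: 9.8, 9.9; 12.0: 9.5, 11.5; 15.0: 8.4, 13.1; 20.0: 5.1, 13.9
- teal (time / h: target / %, other capture product / %): 1.00: 14.1, 9.8; 2.00: 12.9, 17.1; 3.00: 9.0, 18.5; 6.00: 5.5, 25.3; 12.0: 3.0, 24.9
- ochre (time / h: target / %, other capture product / %): 2.00: 7.0, 3.9; 4.00: 10.1, 3.8; 6.00: 9.3, 9.2; 12.0: 6.9, 10.8; 25.0: 3.7, 10.7
- violet (time / h: target / %, other capture product / %): 2.50: 8.0, 23.6; 5.00: 3.6, 29.0; 8.00: 4.3, 32.2; 10.0: 4.5, 31.8; 12.0: 3.7, 32.9

(each reading ± 1 percentage point)



1. the flask with the highest share of target in target plus other capture product ("all alike" if they lie within 1.5 percentage points) (winter / summer / noon / midnight / all alike)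
2. share of target in target plus other capture product at the end, winter
3. share of target in target plus other capture product at the end, summer
4. share of target in target plus other capture product at the end, noon
5. share of target in target plus other capture product at the end, midnight

The next charge is a choice among these flasks, and the following reckoning is my own. If a short-lived common intermediate stands at a steady level, it hands material to the two nucleophiles in proportion to their amounts, each amount weighted by its own rate constant. Target over other capture product, multiplied by second nucleophile over first nucleophile, should then hold across charges at a given age. Read in the teal run at 2.00 h, that number is 1.94, a selectivity factor stamped with its age. The violet run tests it on other readings: with 3.6 equiv of second nucleophile and the impurity level of midnight, it predicts a ratio of 0.377, and violet reads 0.339 at 2.50 h.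

The midnight flask feeds at 40 °C. Taking those hours as lost to ageing, its clock at 60 °C runs 2.00 h, the age of the stamp, so its charged ratio gives a share of 43.0 %. Product in winter ages between 2.00 h and 10 h at 60 °C, and in noon 10 h, so the reckoning places them under midnight. The decision is to charge midnight with its nucleophile amounts unchanged.

The forecast also picks midnight, giving midnight 42 % (30 % to 54 %), winter 25 % (17 % to 33 %), summer 15 % (10 % to 20 %) and noon 14 % (9 % to 19 %), on the ground that “the end share reflects product age”.

The flasks give midnight 40.7 %, winter 23.0 %, summer 17.0 % and noon 17.0 %, so midnight stands highest.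

    second nucleophile + intermediate → other capture product (k = 444 /M/h, Ea = 53.0 kJ/mol)
    starting material + protic impurity → quenched substrate (k = 6.78 /M/h, Ea = 62.0 kJ/mol)
    first nucleophile + intermediate → target (k = 3160 /M/h, Ea = 51.0 kJ/mol)
    target ⇌ isomer of the product (K = 8.60, k = 1.04 /h, Ea = 94.0 kJ/mol, ΔH = −1.00 kJ/mol)
    starting material ⇌ intermediate (K = 0.140, k = 0.442 /h, Ea = 102 kJ/mol, ΔH = −76.0 kJ/mol)
    (constants at 60 °C)

The drain is the reaction of target to isomer of the product: with it taken away, both ways, the gap between midnight and noon shrinks from 24 percentage points to 2.9 points, the largest single effect on that gap. The forecast's choice would fail with time: at 100 h midnight gives 17.4 % and noon 16.7 %. On the neighbour like midnight but with 1.80 equiv of first nucleophile, the stamped factor gives a ratio of 1.94 and a share of 66.0 %; the computed flask gives 67.3 %.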